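**Retrosynthetic overview**

1. Endgame: target 17 ⇐ Mitsunobu benzoylation with inversion at C9 of alcohol 15 ⇐ hydroxyl-directed hydrogenation of the C7 exocyclic methylene of 14 ⇐ dynamic kinetic transfer hydrogenation of ketone 13 ⇐ fluoride de-esterification of 11.
2. Key disconnection: 11 ⇒ biaryl phenol β-keto ester 9 + methyl propargyl carbonate 10. One palladium-catalysed (5+2) dearomatising spiroannulation makes C7–C8 and C5–C6, closes the seven-membered ring C, creates the spiro quaternary carbon and turns phenol ring A into the dienone.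
3. Enabling feature: the spiro carbon C5 is the para carbon of a 4-hydroxy-3,5-dimethoxyphenyl ring A in disguise, and C8 is the α-carbon of the C9 benzylic ketone. These two nucleophilic carbons are 1,5-related through C4a–C9a of ring B, so a three-carbon propargyl unit can bridge them (central carbon → C7, ends → C6 and the 7-methyl). The two arms of the dienone are identical, so C5 is not a stereocentre.
4. 9 ⇒ Suzuki coupling of aryl bromide 7 with boronate 8; 7 ⇒ crossed Claisen condensation of acid chloride 5 (from 4) with ester 3 (from 1 + 2).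
5. Ring order: rings A and B are bought as arenes and joined in step 4; ring C is the only ring that is built (step 5), and the same event converts ring A into the cyclohexadienone.

Key step: step 5

Remarks. Locants: C5 spiro carbon, C6 ring CH2, C7 and C8 the methyl-bearing carbons, C9 the oxygenated benzylic carbon, C4a/C9a the ring B carbons bonded to C5/C9; dienone ring locants are primed. Compounds 7, 9 and 13 are stereolabile at the carbon α to the ketone and 11 is formed racemic; all three stereocentres of the target are fixed in steps 7 to 9. Assumption: 1, 2, 4, 8, 10 and 16 are taken as commercially available.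

**Route**

Step 1
Reactants: 1 propanoyl chloride; 2 2-(trimethylsilyl)ethanol
Product: 3 2-(trimethylsilyl)ethyl propanoate
Conditions: Et3N, DMAP (cat.), CH2Cl2, 0 °C to rt
Reagents that add atoms: none
Why: Acylation of a primary alcohol by an acid chloride (nucleophilic acyl substitution) is reliable, and the 2-(trimethylsilyl)ethyl ester is chosen because fluoride removes it later without acid, heat or hydride.

Step 2
Reactants: 4 2-bromo-3,4,5-trimethoxybenzoic acid
Product: 5 2-bromo-3,4,5-trimethoxybenzoyl chloride
Conditions: (COCl)2, DMF (cat.), CH2Cl2, 0 °C to rt; evaporate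
Reagents that add atoms: oxalyl chloride, ClC(=O)C(=O)Cl
Why: Vilsmeier-type activation with oxalyl chloride and catalytic DMF converts the benzoic acid into its acid chloride with only gaseous by-products and leaves the aryl bromide and methyl ethers untouched.

Step 3
Reactants: 5 2-bromo-3,4,5-trimethoxybenzoyl chloride; 3 2-(trimethylsilyl)ethyl propanoate
Product: 7 2-(trimethylsilyl)ethyl 3-(2-bromo-3,4,5-trimethoxyphenyl)-2-methyl-3-oxopropanoate, via lithium ester enolate 6 (not isolated)
Conditions: LiN(iPr)2 (2.1 equiv.), 3 (2.1 equiv.), THF, −78 °C; then 5, −78 to −40 °C; aq. NH4Cl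
Reagents that add atoms: none
Why: Crossed Claisen condensation (C-acylation of a preformed lithium ester enolate by a non-enolisable aroyl chloride), in which the second equivalent of enolate absorbs the acidic proton of the β-keto ester and the amide base at −78 °C does not touch the aryl bromide.

Step 4
Reactants: 7 2-(trimethylsilyl)ethyl 3-(2-bromo-3,4,5-trimethoxyphenyl)-2-methyl-3-oxopropanoate; 8 2,6-dimethoxy-4-(4,4,5,5-tetramethyl-1,3,2-dioxaborolan-2-yl)phenol
Product: 9 2-(trimethylsilyl)ethyl 3-[2-(4-hydroxy-3,5-dimethoxyphenyl)-3,4,5-trimethoxyphenyl]-2-methyl-3-oxopropanoate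
Conditions: Pd(OAc)2 (5 mol %), SPhos (10 mol %), K3PO4, toluene/H2O (10:1), 80 °C
Reagents that add atoms: none
Why: Suzuki–Miyaura coupling with a dialkylbiarylphosphine ligand suited to a di-ortho-substituted aryl bromide, in which the free phenol and the β-keto ester are carried as their potassium salts under mild phosphate base.

Step 5
Reactants: 9 2-(trimethylsilyl)ethyl 3-[2-(4-hydroxy-3,5-dimethoxyphenyl)-3,4,5-trimethoxyphenyl]-2-methyl-3-oxopropanoate; 10 methyl prop-2-yn-1-yl carbonate
Product: 11 racemic 2-(trimethylsilyl)ethyl 2,3,4,3',5'-pentamethoxy-8-methyl-7-methylidene-4',9-dioxo-6,7,8,9-tetrahydrospiro[benzo[7]annulene-5,1'-cyclohexa[2,5]diene]-8-carboxylate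
Conditions: Pd2(dba)3·CHCl3 (2.5 mol %), Xantphos (6 mol %), 1,4-dioxane (0.01 M), 60 °C, slow addition of 10 (1.2 equiv.)
Reagents that add atoms: none
Why: Proposed new method: Oxidative addition of zerovalent palladium to 10 with loss of CO2 should give a cationic η3-propargyl/allenyl palladium species and methoxide; methoxide deprotonates the most acidic C–H of 9 (the carbon between ketone and ester), this soft carbanion attacks the central carbon, the palladacyclobutene so formed is protonated by the phenol, and the para carbon of the resulting 2,6-dimethoxyphenolate attacks a CH2 terminus of the 2-substituted π-allyl palladium and releases the catalyst. The closest known reaction type is the palladium-catalysed double substitution of propargyl carbonates by tethered bis-nucleophiles, including dearomatising variants that end at indole C3, together with the palladium-catalysed intramolecular ipso-allylation of para-substituted phenols, both of which close five- and six-membered spiro rings; closing a seven-membered ring at a phenol para carbon in this cascade is the extension. Ring C closes by outer-sphere attack on the allyl terminus, exo with respect to the departing palladium and spiro (ipso) at the phenol para carbon, so the central carbon becomes C7 with its exocyclic CH2 and the attacked terminus becomes C6; the two allyl termini are equivalent, so no regiochemical question arises. The only new stereocentre is the quaternary C8, formed racemic and deleted in step 6, and C5 is not stereogenic because both arms of the dienone are identical. The step needs the ester-activated carbon to react first and at the central carbon, which its higher acidity and softness secure, and the methyl group on that carbon leaves no enolisable hydrogen after the first bond, so furan formation through an enol oxygen is shut off. Closure at carbon and not oxygen is secured by geometry, since the phenolate oxygen and the methoxy-bearing ortho carbons cannot reach the allyl unit and only the para carbon lies within a seven-membered transition state, while the flanking methoxy groups and high dilution hold back intermolecular O-allylation.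

Step 6
Reactants: 11 racemic 2-(trimethylsilyl)ethyl 2,3,4,3',5'-pentamethoxy-8-methyl-7-methylidene-4',9-dioxo-6,7,8,9-tetrahydrospiro[benzo[7]annulene-5,1'-cyclohexa[2,5]diene]-8-carboxylate
Product: 13 racemic 2,3,4,3',5'-pentamethoxy-8-methyl-7-methylidene-7,8-dihydrospiro[benzo[7]annulene-5,1'-cyclohexa[2,5]diene]-4',9(6H)-dione, via tetrabutylammonium carboxylate 12 (not isolated)
Conditions: Bu4NF (1.5 equiv.), THF, 0 °C to rt; AcOH quench at 0 °C; used at once in step 7
Reagents that add atoms: none
Why: Fluoride attacks silicon and fragments the 2-(trimethylsilyl)ethyl ester to ethene and the carboxylate, the naked β-keto carboxylate loses CO2, and kinetic α-protonation of the dienolate by acetic acid should give the β,γ-unsaturated ketone without acid, heat or hydride reaching the dienone or the exocyclic alkene.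

Step 7
Reactants: 13 racemic 2,3,4,3',5'-pentamethoxy-8-methyl-7-methylidene-7,8-dihydrospiro[benzo[7]annulene-5,1'-cyclohexa[2,5]diene]-4',9(6H)-dione
Product: 14 (8S,9S)-9-hydroxy-2,3,4,3',5'-pentamethoxy-8-methyl-7-methylidene-6,7,8,9-tetrahydrospiro[benzo[7]annulene-5,1'-cyclohexa[2,5]dien]-4'-one
Conditions: RuCl[(S,S)-TsDPEN](p-cymene) (2 mol %), HCO2H/Et3N (5:2), EtOAc, 25 °C
Reagents that add atoms: none
Why: Noyori–Ikariya asymmetric transfer hydrogenation with dynamic kinetic resolution: C8, being both α to the ketone and allylic, should racemise through the enol faster than reduction; the (S,S)-catalyst delivers hydride to the aryl ketone face that gives the (9S)-carbinol and takes the enantiomer whose 8-methyl group lies away from the incoming hydride, so the cis (8S,9S) alcohol is expected as with 2-alkyl-1-tetralones; the catalyst's preference for aryl ketones and the two flanking methoxy groups should spare the dienone carbonyl.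

Step 8
Reactants: 14 (8S,9S)-9-hydroxy-2,3,4,3',5'-pentamethoxy-8-methyl-7-methylidene-6,7,8,9-tetrahydrospiro[benzo[7]annulene-5,1'-cyclohexa[2,5]dien]-4'-one
Product: 15 (7R,8S,9S)-9-hydroxy-2,3,4,3',5'-pentamethoxy-7,8-dimethyl-6,7,8,9-tetrahydrospiro[benzo[7]annulene-5,1'-cyclohexa[2,5]dien]-4'-one
Conditions: [Rh(nbd)(dppb)]BF4 (5 mol %), H2 (40 bar), CH2Cl2, 25 °C
Reagents that add atoms: none
Why: Hydroxyl-directed homogeneous hydrogenation, in which the cationic rhodium catalyst binds the C9 hydroxyl and the homoallylic 1,1-disubstituted alkene and adds hydrogen to the alkene face syn to the hydroxyl, so the new 7-methyl group ends anti to the hydroxyl and to the 8-methyl group (7R) while the undirected trisubstituted methoxy enone double bonds should stay.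

Step 9
Reactants: 15 (7R,8S,9S)-9-hydroxy-2,3,4,3',5'-pentamethoxy-7,8-dimethyl-6,7,8,9-tetrahydrospiro[benzo[7]annulene-5,1'-cyclohexa[2,5]dien]-4'-one; 16 benzoic acid
Product: 17 (7R,8S,9R)-2,3,4,3',5'-pentamethoxy-7,8-dimethyl-4'-oxo-6,7,8,9-tetrahydrospiro[benzo[7]annulene-5,1'-cyclohexa[2,5]dien]-9-yl benzoate (CNP0201356.1)
Conditions: PPh3, DIAD, toluene, 0 °C to rt
Reagents that add atoms: none
Why: Mitsunobu esterification, in which benzoate displaces the alkoxyphosphonium of the benzylic alcohol with inversion at C9 and enters anti to the 8-methyl group, so the benzoate ends trans to the 8-methyl and cis to the 7-methyl group as in the target; any ionisation of the electron-rich benzylic centre should be captured from the same less hindered face.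

**Compound list**

1 | propanoyl chloride | CCC(=O)Cl | starting material
2 | 2-(trimethylsilyl)ethanol | C[Si](C)(C)CCO | starting material
3 | 2-(trimethylsilyl)ethyl propanoate | CCC(=O)OCC[Si](C)(C)C | intermediate
4 | 2-bromo-3,4,5-trimethoxybenzoic acid | OC(=O)c1cc(OC)c(OC)c(OC)c1Br | starting material
5 | 2-bromo-3,4,5-trimethoxybenzoyl chloride | ClC(=O)c1cc(OC)c(OC)c(OC)c1Br | intermediate
6 | lithium enolate of 2-(trimethylsilyl)ethyl propanoate (not isolated) | CC=C(O[Li])OCC[Si](C)(C)C | intermediate
7 | 2-(trimethylsilyl)ethyl 3-(2-bromo-3,4,5-trimethoxyphenyl)-2-methyl-3-oxopropanoate (racemic, stereolabile) | CC(C(=O)OCC[Si](C)(C)C)C(=O)c1cc(OC)c(OC)c(OC)c1Br | intermediate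
8 | 2,6-dimethoxy-4-(4,4,5,5-tetramethyl-1,3,2-dioxaborolan-2-yl)phenol | COc1cc(cc(OC)c1O)B1OC(C)(C)C(C)(C)O1 | starting material
9 | 2-(trimethylsilyl)ethyl 3-[2-(4-hydroxy-3,5-dimethoxyphenyl)-3,4,5-trimethoxyphenyl]-2-methyl-3-oxopropanoate (racemic, stereolabile) | CC(C(=O)OCC[Si](C)(C)C)C(=O)c1cc(OC)c(OC)c(OC)c1-c1cc(OC)c(O)c(OC)c1 | intermediate
10 | methyl prop-2-yn-1-yl carbonate | C#CCOC(=O)OC | starting material
11 | racemic 2-(trimethylsilyl)ethyl 2,3,4,3',5'-pentamethoxy-8-methyl-7-methylidene-4',9-dioxo-6,7,8,9-tetrahydrospiro[benzo[7]annulene-5,1'-cyclohexa[2,5]diene]-8-carboxylate | COC1=CC2(C=C(OC)C1=O)CC(=C)C(C)(C(=O)OCC[Si](C)(C)C)C(=O)c1cc(OC)c(OC)c(OC)c12 | intermediate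
12 | tetrabutylammonium 2,3,4,3',5'-pentamethoxy-8-methyl-7-methylidene-4',9-dioxo-6,7,8,9-tetrahydrospiro[benzo[7]annulene-5,1'-cyclohexa[2,5]diene]-8-carboxylate (racemic, not isolated) | COC1=CC2(C=C(OC)C1=O)CC(=C)C(C)(C(=O)[O-])C(=O)c1cc(OC)c(OC)c(OC)c12.CCCC[N+](CCCC)(CCCC)CCCC | intermediate
13 | racemic 2,3,4,3',5'-pentamethoxy-8-methyl-7-methylidene-7,8-dihydrospiro[benzo[7]annulene-5,1'-cyclohexa[2,5]diene]-4',9(6H)-dione | COC1=CC2(C=C(OC)C1=O)CC(=C)C(C)C(=O)c1cc(OC)c(OC)c(OC)c12 | intermediate
14 | (8S,9S)-9-hydroxy-2,3,4,3',5'-pentamethoxy-8-methyl-7-methylidene-6,7,8,9-tetrahydrospiro[benzo[7]annulene-5,1'-cyclohexa[2,5]dien]-4'-one | COC1=CC2(C=C(OC)C1=O)CC(=C)[C@H](C)[C@H](O)c1cc(OC)c(OC)c(OC)c12 | intermediate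
15 | (7R,8S,9S)-9-hydroxy-2,3,4,3',5'-pentamethoxy-7,8-dimethyl-6,7,8,9-tetrahydrospiro[benzo[7]annulene-5,1'-cyclohexa[2,5]dien]-4'-one | COC1=CC2(C=C(OC)C1=O)C[C@@H](C)[C@H](C)[C@H](O)c1cc(OC)c(OC)c(OC)c12 | intermediate
16 | benzoic acid | OC(=O)c1ccccc1 | starting material
17 | (7R,8S,9R)-2,3,4,3',5'-pentamethoxy-7,8-dimethyl-4'-oxo-6,7,8,9-tetrahydrospiro[benzo[7]annulene-5,1'-cyclohexa[2,5]dien]-9-yl benzoate | COC1=CC2(C=C(OC)C1=O)C[C@@H](C)[C@H](C)[C@@H](OC(=O)c1ccccc1)c1cc(OC)c(OC)c(OC)c12 | target

**Step count and risks**

Total step count: 9. Longest linear sequence: 8 steps (4 → 17, steps 2 to 9).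

Steps most likely to fail:

Step 5. Intermolecular O-allylation and oligomerisation may outrun the seven-membered closure, or the allylic C5–C6 bond may re-ionise under the catalyst, driven by rearomatisation of ring A. The fallback makes the two bonds one at a time by known reactions; it sets out from 3 and 5 and comes back at 11. Palladium-catalysed α-alkenylation of the lithium enolate of 3 with commercial (2-bromoallyl)trimethylsilane (Pd(dba)2, P(tBu)3, LiNCy2, toluene, rt) should give 2-(trimethylsilyl)ethyl 2-methyl-3-[(trimethylsilyl)methyl]but-3-enoate F1. Its lithium dienolate (LiN(iPr)2, THF, −78 °C) is C-acylated at the α-carbon by 5 to give 2-(trimethylsilyl)ethyl 2-(2-bromo-3,4,5-trimethoxybenzoyl)-2-methyl-3-[(trimethylsilyl)methyl]but-3-enoate F2, which already holds the C7–C8 bond and the quaternary carbon. Suzuki coupling with 8 under the conditions of step 4 gives 2-(trimethylsilyl)ethyl 2-[2-(4-hydroxy-3,5-dimethoxyphenyl)-3,4,5-trimethoxybenzoyl]-2-methyl-3-[(trimethylsilyl)methyl]but-3-enoate F3. Oxidation of the phenol with PhI(OAc)2 in (CF3)2CHOH at −20 °C then closes C5–C6 irreversibly: the tethered allylsilane attacks the para carbon of the phenoxonium ion and loses silicon (dearomatising oxidative Hosomi–Sakurai-type spirocyclisation, a known way to spirodienones), which gives 11 with the exocyclic methylene at C7.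

Step 7. Hydride transfer to the dienone carbonyl, migration of the exocyclic double bond into conjugation with the ketone, or racemisation at C8 that is too slow for a dynamic resolution may each erode the result. The fallback moves the reduction from the ruthenium hydride to an enzyme; it sets out from 13 and comes back at 14 and makes no new compound. A ketoreductase chosen from a commercial panel for (S)-selective reduction of aryl ketones is used with NADPH recycled by glucose dehydrogenase and glucose, in phosphate buffer (pH 7.5 to 8) with a little DMSO at 30 °C. Under these conditions C8 should still epimerise through the enol, and the binding pocket should discriminate the aryl ketone from the dienone carbonyl.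

Step 9. Elimination across C8–C9 to the styrene, ionisation of the electron-rich benzylic centre with loss of stereospecificity, or failure of the hindered carbinol to form the alkoxyphosphonium may intervene. The fallback replaces substitution by an oxidation–reduction sequence with reagent control; it sets out from 15 and comes back at 17. Dess–Martin periodinane (CH2Cl2, NaHCO3, 0 °C) should give (7R,8S)-2,3,4,3',5'-pentamethoxy-7,8-dimethyl-7,8-dihydrospiro[benzo[7]annulene-5,1'-cyclohexa[2,5]diene]-4',9(6H)-dione F4, in which the methyl groups already have the trans arrangement. Corey–Bakshi–Shibata reduction ((S)-Me-CBS oxazaborolidine, BH3·SMe2, THF, −30 °C) delivers hydride under catalyst control to give (7R,8S,9R)-9-hydroxy-2,3,4,3',5'-pentamethoxy-7,8-dimethyl-6,7,8,9-tetrahydrospiro[benzo[7]annulene-5,1'-cyclohexa[2,5]dien]-4'-one F5. Benzoylation (BzCl, DMAP, pyridine, CH2Cl2, 0 °C) then gives 17 with retention.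

**Further compounds**

F1 | step 5 | 2-(trimethylsilyl)ethyl 2-methyl-3-[(trimethylsilyl)methyl]but-3-enoate (racemic) | CC(C(=C)C[Si](C)(C)C)C(=O)OCC[Si](C)(C)C
F2 | step 5 | 2-(trimethylsilyl)ethyl 2-(2-bromo-3,4,5-trimethoxybenzoyl)-2-methyl-3-[(trimethylsilyl)methyl]but-3-enoate (racemic) | CC(C(=C)C[Si](C)(C)C)(C(=O)OCC[Si](C)(C)C)C(=O)c1cc(OC)c(OC)c(OC)c1Br
F3 | step 5 | 2-(trimethylsilyl)ethyl 2-[2-(4-hydroxy-3,5-dimethoxyphenyl)-3,4,5-trimethoxybenzoyl]-2-methyl-3-[(trimethylsilyl)methyl]but-3-enoate (racemic) | CC(C(=C)C[Si](C)(C)C)(C(=O)OCC[Si](C)(C)C)C(=O)c1cc(OC)c(OC)c(OC)c1-c1cc(OC)c(O)c(OC)c1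
F0 | step 7 | none | none
F4 | step 9 | (7R,8S)-2,3,4,3',5'-pentamethoxy-7,8-dimethyl-7,8-dihydrospiro[benzo[7]annulene-5,1'-cyclohexa[2,5]diene]-4',9(6H)-dione | COC1=CC2(C=C(OC)C1=O)C[C@@H](C)[C@H](C)C(=O)c1cc(OC)c(OC)c(OC)c12
F5 | step 9 | (7R,8S,9R)-9-hydroxy-2,3,4,3',5'-pentamethoxy-7,8-dimethyl-6,7,8,9-tetrahydrospiro[benzo[7]annulene-5,1'-cyclohexa[2,5]dien]-4'-one | COC1=CC2(C=C(OC)C1=O)C[C@@H](C)[C@H](C)[C@@H](O)c1cc(OC)c(OC)c(OC)c12
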